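Q, the product wanted, is a way station in the books of Z, the limiting reagent, so I keep a ledger of where the Z charged goes.

| flask | Z | D | remark | time |
|---|---|---|---|---|
| larch | 0.60 M | 29 mM (held) | run made earlier |  |
| flask | 0.40 M | 29 mM (held) |  | 25 min |

- larch (time / min: Q / %, Z / %): 1.00: 4.1, 94.5; 2.00: 7.9, 89.9; 3.00: 10.4, 87.5; 4.00: 10.9, 84.9; 5.00: 11.7, 82.5

(each reading ± 0.5 percentage points)

- time, not beyond 25 min, at which the flask holds most Q
- the amount of Q, in percent of the Z charged, at that time

- at the start none of D is in solution

The larch run at 5.00 min, in percent of the Z charged, reads:

Z still there: 82.5%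
Standing as Q: 11.7%
Gone past Q: 5.80%

I book that last entry as having passed through Q. Summed minute by minute, with the last reading counted by half, the larch readings of Q come to 39.1% of the charge held for one minute. So:

drain constant = gone past Q / Q held over time = 0.148 min⁻¹

That drain constant, the share of standing Q that passes on each minute, is a reading, and each entry behind it carries a scatter of 0.5 percentage points.

[Q] climbs while Z's fall per minute exceeds drain constant × [Q], and it peaks where the two cross. By this reckoning Q in the larch run loses 1.73% each minute at the end, less than the 2.50% by which Z falls, so that run stops before its crossing. I carry the constant unchanged to the flask, which is my assumption.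

The forecast says 8 min and 12.5%, on the ground that “Q is therefore an intermediate”.

The flask holds most Q at 5.50 min, with 12.5%, earlier than forecast, while E already stands at 8.45%.

    D ⇌ L, rate k1*(csat - [L]) (kL = 0.0460 s⁻¹)
    Z + L ⇌ Q (K = 12.0 M⁻¹, k = 0.120 M⁻¹ s⁻¹)
    L + Q → E (k = 0.170 M⁻¹ s⁻¹)
    L → G (k = 0.0150 s⁻¹)

At that peak the drain constant gives an outflow of 1.86% of the charge each minute, and Z in the flask falls on average by 1.91% each minute from the peak up to 12.5 min. For the same flask left until 15 min, the constant books 4 points of new E after 12.5 min, and that flask shows 4.9 points.

The earlier runs and the new flask come from a simulation on assumed constants; noise was put on by code.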